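The zeta run opened the meeting: at 2 mol% of initiator, it had 93.6% of its free monomer in chains after 2.50 d.

all flasks: free monomer 20 mM
- zeta: initiator 2 mol%; run made earlier
- eta: initiator 3.8 mol%; run made earlier
- delta: initiator 5.9 mol%; run made earlier
- south-west: initiator 2.6 mol%; time 5.0 d
- east: initiator 5 mol%; time 5.0 d

| run | time / d | monomer in chains / % |
|---|---|---|
| zeta | 0.333 | 34.7 |
| zeta | 0.833 | 63.2 |
| zeta | 1.67 | 85.6 |
| zeta | 2.50 | 93.6 |
| eta | 0.208 | 31.2 |
| eta | 0.500 | 57.9 |
| eta | 1.04 | 82.6 |
| eta | 2.50 | 99.0 |
| delta | 0.625 | 74.8 |
| delta | 1.25 | 94.0 |
| delta | 2.08 | 99.0 |
| delta | 2.50 | 100.1 |

(readings scatter by 0.5 percentage points)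

- the average divides the monomer in chains by the number of chains, living and dead together; two radicals that join make one chain
- the earlier runs do not show the number of chains; that part of a forecast is a guess

* which of the two ends with the longer chains by the average number of monomer units in a chain (living and dead chains, two that joined counted as one) ("neither" if they lie within 10%) (south-west / east / neither)
* average number of monomer units in a chain (living and dead chains, two that joined counted as one) at the end, south-west
* average number of monomer units in a chain (living and dead chains, two that joined counted as one) at the end, east

The chair noted that the earlier runs do not show the number of chains. The forecaster argued from the rates, which he read as “steady-state radicals with bimolecular termination”. His forecast named south-west as longer. It gave 100 for south-west, within 60 to 175, and 53 for east, within 31 to 92. He called his radical efficiency a guess.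

I proposed freezing one quantity. South-west charges 38.5 free monomer per initiator, and east charges 20.0. Call this L, the charge length: free monomer charged per initiator charged. I assumed that each spent initiator gives two radicals, and that these join into one chain. The average length is then L divided by s, the share of initiator spent while free monomer lasts. With equal s, south-west would be longer by a factor of 1.93, which is more than the margin of 10% requires. Unlike the forecast, this reckoning uses no efficiency. But delta had 99.0% in chains by 2.08 d, so I warned that east might stop making chains early, with a smaller s.

    2 free monomer → self-condensation product (k = 2.00 × 10⁻⁵ L mol⁻¹ min⁻¹)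
    free monomer + initiating radical → growing radical + monomer in chains (k = 1.90 × 10⁵ L mol⁻¹ s⁻¹)
    initiator → 2 initiating radical (k = 2.40 × 10⁻⁴ min⁻¹)
    2 growing radical → dead chain (k = 9.50 × 10⁷ L mol⁻¹ s⁻¹)
    free monomer + growing radical → monomer in chains + growing radical, rate k5*[growing radical]*[free monomer] (k = 2.20 × 10⁵ L mol⁻¹ min⁻¹)

The flask gives south-west as longer, with a number-average degree of polymerisation of 46.7 for south-west and 32.9 for east. South-west keeps 18% of its initiator, so L over the spent share gives 47.0. East keeps 18%, and the same division gives 24.4, against its 32.9; there, free monomer stands at 0% and initiating radical at 0.429 mM. The neighbouring flask is south-west with 1.6 mol% of initiator, so L is 62.5. It keeps 18% of its initiator and 1.5% of its free monomer, which gives 75.1. The simulated neighbouring flask gives 74.8.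

The numbers in the tables are simulated on assumed constants; scatter was added.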